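(The earlier runs and the new flask were computed with constants of no real substance, noise included.)

We decide to count the part of the charge not yet turned into product at the end, not the product made.

| flask | substrate | reagent | free catalyst | second catalyst | remark | time |
|---|---|---|---|---|---|---|
| dusk | 0.12 M | 0.12 M | 0.78 mM | 2.8 mM | run made earlier |  |
| midnight | 0.12 M | 0.12 M | 0.78 mM | 6.4 mM | run made earlier |  |
| spring | 0.12 M | 0.12 M | 0.78 mM | 8.1 mM | run made earlier |  |
| Thursday's | 0.12 M | 0.120 M | 0.78 mM | 4.0 mM |  | 10 min |
| Wednesday's | 0.12 M | 0.120 M | 0.78 mM | 6.0 mM |  | 10 min |
| Tuesday's | 0.12 M | 0.120 M | 0.78 mM | 10 mM |  | 10 min |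

| dusk: time / min | dusk: product / % | midnight: time / min | midnight: product / % | spring: time / min | spring: product / % |
|---|---|---|---|---|---|
| 1.33 | 17 | 2.50 | 42 | 1.33 | 25 |
| 4.00 | 51 | 5.00 | 68 | 4.00 | 59 |
| 6.00 | 69 | 8.00 | 81 | 6.00 | 74 |
| 10.0 | 86 | 10.0 | 88 | 10.0 | 90 |

(each reading ± 2 percentage points)

- amount of product at the end, in percent of the substrate charged for Thursday's, Wednesday's, Tuesday's, in this order
- the shape of the row from first to last (hardly changes / falls, then rises / rises all the way / falls all the way / rises, then falls)

- the earlier runs were read with a standard deviation of 2 percentage points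
- "hardly changes" means that all values lie within two and a half points (for a concentration: within two and a half percent of the largest)

1. We fold the charges into one number. For Thursday's flask the second-catalyst ratio is 5.13, second catalyst charged per free catalyst charged. Wednesday's has 7.69 and Tuesday's 12.8, with substrate and reagent charges equal throughout.

2. At 10.0 min the readings leave 14.0 % at ratio 3.59 (dusk), 12.0 % at 8.21 (midnight) and 10.0 % at 10.4 (spring). With the other charges fixed and the time at 10.0 min, we take the fraction left as proportional to the ratio raised to minus e. Dusk and spring give a reading of e = 0.317.

3. We test this on the midnight run, which was not used. The rule leaves 10.8 %, and the reading is 12.0 %, with a scatter of 2 percentage points. At 1.33 min, however, dusk and spring give e = 0.0954, less than at the end. Both values of e come from scattered readings, so we use e for this time and claim nothing for the whole curve.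

4. Starting from the spring reading, our reckoning leaves 12.5 % in Thursday's flask, 11.0 % in Wednesday's and 9.35 % in Tuesday's. In our reckoning, product then rises all the way, by 3.2 points, which is wider than two and a half points. With e resting on two scattered readings, this is a lean.

5. The forecast gives 88 %, 89 % and 89.5 %, and calls the row hardly changes: “The small rise lies within the reading noise, so the row hardly changes.” Its rise is 1.5 points, and there we differ.

6. The flasks give 85.7 %, 88.0 % and 90.0 %: rises all the way.

    substrate + free catalyst → free catalyst + intermediate (k = 6.00 L mol⁻¹ s⁻¹)
    reagent + second catalyst + intermediate → second catalyst + product (k = 66.0 L² mol⁻² s⁻¹)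

Our ratio of 5.13 put 12.5 % left in Thursday's flask, where 14 % of the reagent stood; at 12.8 it put 9.35 % left in Tuesday's flask, against 10 %. Thursday's ratio times 1.32 is 6.77, the substrate half-life 2.5 min over the intermediate half-life 0.36 min as charged. In Thursday's flask the substrate step ran with free catalyst at 100 % of its charge and had half its turnover behind it by 2.26 min. The second step followed on the intermediate, which stood at 11.0 % at 5.00 min and 8.23 % at 10.0 min, beside 6.03 % substrate, while Tuesday's flask held the same substrate and 4.02 % intermediate.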